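Everything rests on cutting the bond between the syringyl ring and C2 of the oxane. The C2–C3–C4 unit of that ring (benzylic ether carbon, methylene, carbinol) is a latent vinylogous ester, so C2 is brought in as the lactone carbonyl of an (S)-4-methoxy-5,6-dihydropyran-2-one, made by one catalytic asymmetric hetero-Diels–Alder reaction. An aryllithium adds to that carbonyl and acid transposes the oxygen function to C4 (Stork–Danheiser): one operation joins both halves and unveils a 6-aryl-2,3-dihydropyran-4-one. The single catalyst-set centre C6 then relays C2 (hydrogenation, which also removes both benzyl groups) and C4 (hydride reduction).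

Key step: step 6

Remark: in the Why lines and in the fallbacks, C2, C4 and C6 always mean the atoms that become C2 (aryl-bearing), C4 (carbinol) and C6 (side-chain-bearing) of the target oxane; compound names keep their own IUPAC locants.
Assumption: the (R)-BINOL–Ti(IV) catalyst of step 4 is taken to deliver the (S)-lactone; should the sense of induction prove opposite, (S)-BINOL would be used.

Step 1
Reactants: 1 3-(4-hydroxy-3-methoxyphenyl)propan-1-ol (dihydroconiferyl alcohol)
Product: 2 3-[4-(benzyloxy)-3-methoxyphenyl]propan-1-ol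
Conditions: BnBr, K2CO3, acetone, reflux
Reagents that add atoms: benzyl bromide, BrCc1ccccc1
Why: Williamson ether synthesis; K2CO3 deprotonates only the phenol, so the phenoxide is benzylated and the primary alcohol stays free.

Step 2
Reactants: 2 3-[4-(benzyloxy)-3-methoxyphenyl]propan-1-ol
Product: 3 3-[4-(benzyloxy)-3-methoxyphenyl]propanal
Conditions: TEMPO (cat.), PhI(OAc)2, CH2Cl2, rt
Reagents that add atoms: none
Why: TEMPO/oxoammonium oxidation of a primary alcohol stops at the aldehyde under neutral conditions that the aryl ethers tolerate.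

Step 3
Reactants: 4 methyl (E)-3-methoxybut-2-enoate
Product: 5 (1Z)-1,3-dimethoxy-1-(trimethylsilyloxy)buta-1,3-diene (Brassard's diene)
Conditions: LDA, THF, −78 °C; TMSCl, −78 °C to rt
Reagents that add atoms: chlorotrimethylsilane, C[Si](C)(C)Cl
Why: γ-deprotonation of the vinylogous ester and O-silylation of the dienolate (silyl ketene acetal formation) should give the diene, whose ketene acetal geometry is of no consequence because that carbon becomes the lactone carbonyl.

Step 4
Reactants: 3 3-[4-(benzyloxy)-3-methoxyphenyl]propanal; 5 Brassard's diene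
Product: 7 (6S)-6-{2-[4-(benzyloxy)-3-methoxyphenyl]ethyl}-4-methoxy-5,6-dihydro-2H-pyran-2-one, via silyl aldol adduct 6 (not isolated)
Conditions: (R)-BINOL (20 mol %), Ti(OiPr)4 (10 mol %), 4 Å MS, toluene, 0 °C; then TFA, CH2Cl2, 0 °C
Reagents that add atoms: none
Why: Catalytic asymmetric hetero-Diels–Alder reaction of Brassard's diene, running as a vinylogous Mukaiyama aldol addition followed by acid-promoted lactonisation; the BINOL–Ti(IV) complex shields one face of the coordinated aldehyde and sets C6 (S), the only stereocentre set by a catalyst.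

Step 5
Reactants: 8 4-bromo-2,6-dimethoxyphenol
Product: 9 2-(benzyloxy)-5-bromo-1,3-dimethoxybenzene
Conditions: BnBr, K2CO3, DMF, 60 °C
Reagents that add atoms: benzyl bromide, BrCc1ccccc1
Why: Williamson ether synthesis of the phenoxide, which protects the phenol for the halogen–lithium exchange with a group that the later hydrogenation removes.

Step 6
Reactants: 9 2-(benzyloxy)-5-bromo-1,3-dimethoxybenzene; 7 (6S)-6-{2-[4-(benzyloxy)-3-methoxyphenyl]ethyl}-4-methoxy-5,6-dihydro-2H-pyran-2-one
Product: 12 (2S)-6-[4-(benzyloxy)-3,5-dimethoxyphenyl]-2-{2-[4-(benzyloxy)-3-methoxyphenyl]ethyl}-2,3-dihydro-4H-pyran-4-one, via aryllithium 10 (not isolated), via lactol 11 (not isolated)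
Conditions: 9, n-BuLi (1.05 equiv), THF, −78 °C; then 7, −78 °C; then 2 M HCl, THF, 0 °C to rt
Reagents that add atoms: water, O (the C4 carbonyl oxygen comes from the aqueous acid; the former lactone carbonyl oxygen leaves as water)
Why: Bromine–lithium exchange gives aryllithium 10, which adds 1,2 to the lactone carbonyl of the vinylogous carbonate 7 to form a lithium hemiketal that should persist at −78 °C; on acidification lactol 11 ionises to a 4-methoxy-stabilised oxocarbenium ion, water adds at C4 and methanol is lost, so the carbonyl moves from C2 to C4 and the aryl-substituted dihydropyranone results. The closest known reaction type is the Stork–Danheiser carbonyl transposition of vinylogous esters, combined with the aryllithium-to-lactone addition of C-aryl glycoside synthesis. No ring is closed in the net reaction, since the O1–C6 bond of 7 is kept; should the tetrahedral intermediate open to the δ-hydroxy aryl ketone, acid would re-close the same six-membered ring by hemiketalisation (6-exo-trig) before dehydration. No new stereocentre remains, because the anomeric centre of 11 is lost again, and C6, which is not enolisable, is carried through unchanged. The step needs 1,2-addition to win over γ-deprotonation at C5 and over a second addition; the low temperature, the near-stoichiometric aryllithium, the stability of the cyclic lithium hemiketal and the poor electrophilicity of any ring-opened β-methoxy enone should secure this.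

Step 7
Reactants: 12 (2S)-6-[4-(benzyloxy)-3,5-dimethoxyphenyl]-2-{2-[4-(benzyloxy)-3-methoxyphenyl]ethyl}-2,3-dihydro-4H-pyran-4-one
Product: 13 (2S,6S)-2-(4-hydroxy-3,5-dimethoxyphenyl)-6-[2-(4-hydroxy-3-methoxyphenyl)ethyl]oxan-4-one
Conditions: H2 (1 atm), 10% Pd/C, EtOAc, rt
Reagents that add atoms: none
Why: Heterogeneous catalytic hydrogenation should deliver H2 syn to the C2=C3 bond from the ring face opposite the C6 side chain, so the new C2–H is cis to C6–H and the aryl group and side chain become cis (both equatorial, 2S); the two benzyl ethers are hydrogenolysed in the same operation.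

Step 8
Reactants: 13 (2S,6S)-2-(4-hydroxy-3,5-dimethoxyphenyl)-6-[2-(4-hydroxy-3-methoxyphenyl)ethyl]oxan-4-one
Product: 14 (2S,4R,6S)-2-(4-hydroxy-3,5-dimethoxyphenyl)-6-[2-(4-hydroxy-3-methoxyphenyl)ethyl]oxan-4-ol
Conditions: NaBH4, MeOH, −20 °C
Reagents that add atoms: none
Why: Borohydride reduction; the small hydride should attack the chair ketone, whose two substituents are equatorial, along the axial trajectory and give the equatorial C4 alcohol (4R), cis to both substituents.

Compound list
1 | 3-(4-hydroxy-3-methoxyphenyl)propan-1-ol (dihydroconiferyl alcohol) | COc1cc(CCCO)ccc1O | starting material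
2 | 3-[4-(benzyloxy)-3-methoxyphenyl]propan-1-ol | COc1cc(CCCO)ccc1OCc1ccccc1 | intermediate
3 | 3-[4-(benzyloxy)-3-methoxyphenyl]propanal | COc1cc(CCC=O)ccc1OCc1ccccc1 | intermediate
4 | methyl (E)-3-methoxybut-2-enoate | CO/C(C)=C/C(=O)OC | starting material
5 | (1Z)-1,3-dimethoxy-1-(trimethylsilyloxy)buta-1,3-diene (Brassard's diene) | C=C(OC)/C=C(OC)\O[Si](C)(C)C | intermediate
6 | methyl (2E,5S)-7-[4-(benzyloxy)-3-methoxyphenyl]-3-methoxy-5-(trimethylsilyloxy)hept-2-enoate (silyl aldol adduct, not isolated) | COC(=O)/C=C(/OC)C[C@@H](O[Si](C)(C)C)CCc1ccc(OCc2ccccc2)c(OC)c1 | intermediate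
7 | (6S)-6-{2-[4-(benzyloxy)-3-methoxyphenyl]ethyl}-4-methoxy-5,6-dihydro-2H-pyran-2-one | COc1cc(CC[C@H]2CC(OC)=CC(=O)O2)ccc1OCc1ccccc1 | intermediate
8 | 4-bromo-2,6-dimethoxyphenol | COc1cc(Br)cc(OC)c1O | starting material
9 | 2-(benzyloxy)-5-bromo-1,3-dimethoxybenzene | COc1cc(Br)cc(OC)c1OCc1ccccc1 | intermediate
10 | [4-(benzyloxy)-3,5-dimethoxyphenyl]lithium (not isolated) | [Li]c1cc(OC)c(OCc2ccccc2)c(OC)c1 | intermediate
11 | (6S)-2-[4-(benzyloxy)-3,5-dimethoxyphenyl]-6-{2-[4-(benzyloxy)-3-methoxyphenyl]ethyl}-4-methoxy-5,6-dihydro-2H-pyran-2-ol (lactol, both C2 epimers, lithium alkoxide until the quench, not isolated) | COc1cc(CC[C@H]2CC(OC)=CC(O)(c3cc(OC)c(OCc4ccccc4)c(OC)c3)O2)ccc1OCc1ccccc1 | intermediate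
12 | (2S)-6-[4-(benzyloxy)-3,5-dimethoxyphenyl]-2-{2-[4-(benzyloxy)-3-methoxyphenyl]ethyl}-2,3-dihydro-4H-pyran-4-one | COc1cc(CC[C@H]2CC(=O)C=C(c3cc(OC)c(OCc4ccccc4)c(OC)c3)O2)ccc1OCc1ccccc1 | intermediate
13 | (2S,6S)-2-(4-hydroxy-3,5-dimethoxyphenyl)-6-[2-(4-hydroxy-3-methoxyphenyl)ethyl]oxan-4-one | COc1cc(CC[C@H]2CC(=O)C[C@@H](c3cc(OC)c(O)c(OC)c3)O2)ccc1O | intermediate
14 | (2S,4R,6S)-2-(4-hydroxy-3,5-dimethoxyphenyl)-6-[2-(4-hydroxy-3-methoxyphenyl)ethyl]oxan-4-ol | COc1cc(CC[C@H]2C[C@@H](O)C[C@@H](c3cc(OC)c(O)c(OC)c3)O2)ccc1O | target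

Total step count: 8. Longest linear sequence: 6 steps (steps 1, 2, 4, 6, 7, 8 from dihydroconiferyl alcohol).

Steps most likely to fail

Step 6. The aryllithium may act as a base at C5 (γ-deprotonation followed by β-elimination that opens the lactone), or the tetrahedral intermediate may collapse early and take up a second aryllithium. The fallback sets out from 7 and 9 and comes back at 13; it forms the same aryl–C2 bond under non-basic catalytic conditions. Lactone 7 would be reduced with DIBAL-H (CH2Cl2, −78 °C) and the lactol treated with aqueous acid, the hydride version of the same transposition, to give (2S)-2-{2-[4-(benzyloxy)-3-methoxyphenyl]ethyl}-2,3-dihydro-4H-pyran-4-one F1. Bromide 9 would be converted (n-BuLi, B(OiPr)3, THF, −78 °C, then aqueous acid) into [4-(benzyloxy)-3,5-dimethoxyphenyl]boronic acid F2. Rhodium(I)-catalysed 1,4-addition of F2 to F1 ([Rh(cod)OH]2, dioxane–water) should proceed by axial attack at C2, anti to the C6 side chain, and give the 2,6-trans ketone (2R,6S)-2-[4-(benzyloxy)-3,5-dimethoxyphenyl]-6-{2-[4-(benzyloxy)-3-methoxyphenyl]ethyl}oxan-4-one F3. Hydrogenolysis (H2, Pd/C, EtOAc) would free the phenols to give (2R,6S)-2-(4-hydroxy-3,5-dimethoxyphenyl)-6-[2-(4-hydroxy-3-methoxyphenyl)ethyl]oxan-4-one F4. Catalytic acid (TsOH, CH2Cl2, rt) should then equilibrate F4 to the diequatorial cis ketone 13 through reversible opening of the benzylic C2–O bond, which the para-hydroxy group assists and which leaves C6 untouched.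

Step 4. The unbranched, enolisable aldehyde may give low conversion or eroded enantioselectivity through an uncatalysed background addition. The fallback sets out from 3 and comes back at 7. A catalytic asymmetric vinylogous Mukaiyama aldol addition of 2,2-dimethyl-6-methylidene-4-(trimethylsilyloxy)-1,3-dioxine to 3 (Ti(OiPr)4/BINOL, THF, −78 °C, then acidic desilylation) would give (S)-6-{4-[4-(benzyloxy)-3-methoxyphenyl]-2-hydroxybutyl}-2,2-dimethyl-4H-1,3-dioxin-4-one F5. K2CO3 in methanol should open the dioxinone and close the β-keto-δ-lactone (6S)-6-{2-[4-(benzyloxy)-3-methoxyphenyl]ethyl}oxane-2,4-dione F6. O-Methylation of its enol (Me2SO4, K2CO3, acetone) gives 7.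

Step 7. Facial discrimination on the catalyst surface may be incomplete, because the C6 side chain is pseudo-equatorial and remote from C2, so some of the C2 epimer would form. The fallback sets out from 12 and comes back at 13; it replaces surface control by stereoelectronic control. Conjugate reduction of 12 with L-Selectride (THF, −78 °C) should deliver hydride axially to C2, on the face of C6–H, so the aryl group becomes equatorial. This would give the cis ketone (2S,6S)-2-[4-(benzyloxy)-3,5-dimethoxyphenyl]-6-{2-[4-(benzyloxy)-3-methoxyphenyl]ethyl}oxan-4-one F7 with both benzyl ethers intact. Hydrogenolysis of only the benzyl ethers (H2, Pd/C, EtOAc) then leads to 13.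

Further compounds
F1 | step 6 | (2S)-2-{2-[4-(benzyloxy)-3-methoxyphenyl]ethyl}-2,3-dihydro-4H-pyran-4-one | COc1cc(CC[C@H]2CC(=O)C=CO2)ccc1OCc1ccccc1
F2 | step 6 | [4-(benzyloxy)-3,5-dimethoxyphenyl]boronic acid | COc1cc(B(O)O)cc(OC)c1OCc1ccccc1
F3 | step 6 | (2R,6S)-2-[4-(benzyloxy)-3,5-dimethoxyphenyl]-6-{2-[4-(benzyloxy)-3-methoxyphenyl]ethyl}oxan-4-one | COc1cc(CC[C@H]2CC(=O)C[C@H](c3cc(OC)c(OCc4ccccc4)c(OC)c3)O2)ccc1OCc1ccccc1
F4 | step 6 | (2R,6S)-2-(4-hydroxy-3,5-dimethoxyphenyl)-6-[2-(4-hydroxy-3-methoxyphenyl)ethyl]oxan-4-one | COc1cc(CC[C@H]2CC(=O)C[C@H](c3cc(OC)c(O)c(OC)c3)O2)ccc1O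
F5 | step 4 | (S)-6-{4-[4-(benzyloxy)-3-methoxyphenyl]-2-hydroxybutyl}-2,2-dimethyl-4H-1,3-dioxin-4-one | COc1cc(CC[C@H](O)CC2=CC(=O)OC(C)(C)O2)ccc1OCc1ccccc1
F6 | step 4 | (6S)-6-{2-[4-(benzyloxy)-3-methoxyphenyl]ethyl}oxane-2,4-dione | COc1cc(CC[C@H]2CC(=O)CC(=O)O2)ccc1OCc1ccccc1
F7 | step 7 | (2S,6S)-2-[4-(benzyloxy)-3,5-dimethoxyphenyl]-6-{2-[4-(benzyloxy)-3-methoxyphenyl]ethyl}oxan-4-one | COc1cc(CC[C@H]2CC(=O)C[C@@H](c3cc(OC)c(OCc4ccccc4)c(OC)c3)O2)ccc1OCc1ccccc1
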